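**Assumption:** the target has no stereocentre, so the single-enantiomer requirement is met trivially. The chiral cyclobutenone intermediates are carried as racemates, and their only stereocentre is destroyed in the key step.

**Retrosynthetic overview** (ring numbered C1 = C-nonadecyl, C2 = CH, C3 = C=O, C4 = C-CH3, C5 = C-OH, C6 = C=O)
1. The C5 hydroxyl is unmasked last from its methyl ether (vinylogous ester hydrolysis).
2. The six-membered ring is closed at C3–C4 by a thermal cascade of a 4-allenyl-4-hydroxycyclobutenone: 4π opening, 6π closure, H shift.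
3. Enabling feature: the para carbonyl carbons C3 and C6 can be tied together as a temporary four-membered ring C3–C2=C1–C6, whose C3–C6 bond is not in the target and is cleaved again. C5(O)=C4–CH3 is the tautomer of a 1-oxygenated allene C5(O)=C4=CH2.
4. The cyclobutenone is assembled regiospecifically from a semisquarate: methoxyallenyl anion at the ketone carbonyl, then nonadecyl Grignard at the vinylogous ester carbonyl with 1,3-carbonyl transposition.
5. Ring order: four-membered ring (bought as squarate) first, six-membered ring in the key step.

Key step: step 5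

**Step 1**
Reactants: 1 diisopropyl squarate (3,4-diisopropoxycyclobut-3-ene-1,2-dione)
Product: 3 3-isopropoxycyclobut-3-ene-1,2-dione, via hydride adduct 2 (not isolated)
Conditions: LiAlH(OtBu)3, THF, −78 °C; then 6 M HCl, CH2Cl2, 0 °C to rt
Reagents that add atoms: water, O
Why: Mono 1,2-hydride reduction of the squarate followed by acid-promoted 1,3-carbonyl transposition (loss of the allylic hydroxyl, hydrolysis of the remote enol ether) should give the semisquarate.

**Step 2**
Reactants: 3 3-isopropoxycyclobut-3-ene-1,2-dione; 4 methoxyallene (1-methoxypropa-1,2-diene)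
Product: 7 3-isopropoxy-4-(1-methoxypropa-1,2-dien-1-yl)-4-(trimethylsilyloxy)cyclobut-2-en-1-one (racemic), via 1-lithio-1-methoxyallene 5 (not isolated), via lithium alkoxide 6 (not isolated)
Conditions: 4, n-BuLi, THF, −40 °C; then 3, −78 °C; then TMSCl, −78 to 0 °C; NaHCO3 work-up
Reagents that add atoms: chlorotrimethylsilane, C[Si](C)(C)Cl
Why: The α-lithiated alkoxyallene should add 1,2 to the ketone-like carbonyl next to the C–OiPr carbon and not to the deactivated vinylogous ester carbonyl (the standard regiochemistry of alkoxycyclobutenediones), and the tertiary alkoxide is silylated in situ.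

**Step 3**
Reactants: 7 the silyl ether from step 2; 8 1-bromononadecane
Product: 12 4-(1-methoxypropa-1,2-dien-1-yl)-3-nonadecyl-4-(trimethylsilyloxy)cyclobut-2-en-1-one (racemic), via nonadecylmagnesium bromide 9 (not isolated), via bromomagnesium alkoxide 10 (not isolated), via tertiary trifluoroacetate 11 (not isolated)
Conditions: 8, Mg, THF, 40 °C; then 7, THF, −78 to 0 °C; then TFAA, 2,6-lutidine, −78 °C; aq. NaHCO3
Reagents that add atoms: water, O
Why: Grignard 1,2-addition to the only carbonyl of the 3-alkoxycyclobutenone, then a Stork–Danheiser-type 1,3-carbonyl transposition triggered by trifluoroacetylation, should place the nonadecyl group on the carbon next to the carbinol without exposing the allenyl ether or silyl ether to aqueous acid.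

**Step 4**
Reactants: 12 the silyl ether from step 3
Product: 13 4-hydroxy-4-(1-methoxypropa-1,2-dien-1-yl)-3-nonadecylcyclobut-2-en-1-one (racemic)
Conditions: TBAF, AcOH, THF, −20 °C
Reagents that add atoms: none
Why: Buffered fluoride desilylation of a tertiary trimethylsilyl ether should free the hydroxyl without base-induced opening of the cyclobutenone or isomerisation of the allenyl ether.

**Step 5**
Reactants: 13 the hydroxycyclobutenone from step 4
Product: 16 3-methoxy-2-methyl-5-nonadecylcyclohexa-2,5-diene-1,4-dione, via dienylketene 14 (not isolated), via o-quinone methide 15 (not isolated)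
Conditions: degassed toluene, 110 °C, dilute (0.01 M)
Reagents that add atoms: none
Why: Thermal conrotatory 4π ring opening of the cyclobutenone cleaves the temporary C3–C6 bond and gives the (allenylvinyl)ketene 14; the ketene carbon (future C3) then bonds to the central allene carbon (future C4) in a disrotatory 6π electrocyclisation that closes the six-membered carbocycle as the 6-methylene-2,4-cyclohexadienone 15. A 1,5-hydrogen shift (enol O–H to the exocyclic CH2, equivalent to tautomerisation) then turns the allene terminus into the C4 methyl group and delivers the quinone oxidation level with no external oxidant. The closest known reaction type is the thermal ring expansion of 4-alkenyl- and 4-allenyl-4-oxygenated cyclobutenones to hydroquinones, quinones and o-quinone methides (Moore-type rearrangement). No stereocentre is formed. The selectivity needed is torquoselectivity in the ring opening: the hydroxyl donor rotates outward, so the allenyl group turns inward toward the ketene, which secures the cis-dienylketene geometry and keeps the hydroxyl away from the ketene. The placement of methyl, methoxy and nonadecyl groups is fixed by the connectivity of 13.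

**Step 6**
Reactants: 16 the methoxyquinone from step 5
Product: 17 capiquinone C (3-hydroxy-2-methyl-5-nonadecylcyclohexa-2,5-diene-1,4-dione)
Conditions: 1 M NaOH (aq.), THF/MeOH, 0 °C to rt, argon; then 1 M HCl
Reagents that add atoms: sodium hydroxide, [Na+].[OH-]
Why: The methoxyquinone is a vinylogous ester, so hydroxide addition–elimination at the methoxy-bearing carbon should expel methoxide and give the hydroxyquinone after acidification.

**Compound list**
1 | diisopropyl squarate | CC(C)OC1=C(OC(C)C)C(=O)C1=O | starting material
2 | 4-hydroxy-2,3-diisopropoxycyclobut-2-en-1-one (racemic, present as its aluminate) | CC(C)OC1=C(OC(C)C)C(O)C1=O | intermediate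
3 | 3-isopropoxycyclobut-3-ene-1,2-dione | CC(C)OC1=CC(=O)C1=O | intermediate
4 | methoxyallene | COC=C=C | starting material
5 | 1-lithio-1-methoxyallene | [Li]C(OC)=C=C | intermediate
6 | lithium 2-isopropoxy-1-(1-methoxypropa-1,2-dien-1-yl)-4-oxocyclobut-2-en-1-olate (racemic) | [Li]OC1(C(OC)=C=C)C(=O)C=C1OC(C)C | intermediate
7 | 3-isopropoxy-4-(1-methoxypropa-1,2-dien-1-yl)-4-(trimethylsilyloxy)cyclobut-2-en-1-one (racemic) | C=C=C(OC)C1(O[Si](C)(C)C)C(=O)C=C1OC(C)C | intermediate
8 | 1-bromononadecane | CCCCCCCCCCCCCCCCCCCBr | starting material
9 | nonadecylmagnesium bromide | CCCCCCCCCCCCCCCCCCC[Mg]Br | intermediate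
10 | bromomagnesium 3-isopropoxy-4-(1-methoxypropa-1,2-dien-1-yl)-1-nonadecyl-4-(trimethylsilyloxy)cyclobut-2-en-1-olate (diastereomer mixture) | CCCCCCCCCCCCCCCCCCCC1(O[Mg]Br)C=C(OC(C)C)C1(O[Si](C)(C)C)C(OC)=C=C | intermediate
11 | 3-isopropoxy-4-(1-methoxypropa-1,2-dien-1-yl)-1-nonadecyl-4-(trimethylsilyloxy)cyclobut-2-en-1-yl trifluoroacetate (diastereomer mixture) | CCCCCCCCCCCCCCCCCCCC1(OC(=O)C(F)(F)F)C=C(OC(C)C)C1(O[Si](C)(C)C)C(OC)=C=C | intermediate
12 | 4-(1-methoxypropa-1,2-dien-1-yl)-3-nonadecyl-4-(trimethylsilyloxy)cyclobut-2-en-1-one (racemic) | C=C=C(OC)C1(O[Si](C)(C)C)C(=O)C=C1CCCCCCCCCCCCCCCCCCC | intermediate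
13 | 4-hydroxy-4-(1-methoxypropa-1,2-dien-1-yl)-3-nonadecylcyclobut-2-en-1-one (racemic) | C=C=C(OC)C1(O)C(=O)C=C1CCCCCCCCCCCCCCCCCCC | intermediate
14 | (E)-4-hydroxy-5-methoxy-3-nonadecylhepta-1,3,5,6-tetraen-1-one (dienylketene) | O=C=C/C(CCCCCCCCCCCCCCCCCCC)=C(/O)C(OC)=C=C | intermediate
15 | 4-hydroxy-5-methoxy-6-methylidene-3-nonadecylcyclohexa-2,4-dien-1-one (o-quinone methide) | CCCCCCCCCCCCCCCCCCCC1=CC(=O)C(=C)C(OC)=C1O | intermediate
16 | 3-methoxy-2-methyl-5-nonadecylcyclohexa-2,5-diene-1,4-dione | CCCCCCCCCCCCCCCCCCCC1=CC(=O)C(C)=C(OC)C1=O | intermediate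
17 | capiquinone C | CCCCCCCCCCCCCCCCCCCC1=CC(=O)C(C)=C(O)C1=O | target

**Total step count:** 6. **Longest linear sequence:** 6 steps (1 → 3 → 7 → 12 → 13 → 16 → 17).

**Steps most likely to fail**

Step 5. The free hydroxyl may capture the ketene if part of the material opens with the wrong sense of rotation (lactonisation to a butenolide), and the o-quinone methide may dimerise before the hydrogen shift. The fallback separates the hydrogen shift from the electrocyclic cascade and sets out from 12. The silyl ether 12 would be heated in toluene at 110 °C, so that no hydroxyl is available to the ketene. This should give 5-methoxy-6-methylidene-3-nonadecyl-4-(trimethylsilyloxy)cyclohexa-2,4-dien-1-one F1, which would be treated cold, without isolation, with TBAF/AcOH. Desilylation releases the enol, which tautomerises to the quinone, and the route is rejoined at 16.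

Step 3. The Grignard reagent may deprotonate or reduce the hindered vinylogous ester carbonyl instead of adding, and the allenyl ether may be lost during the transposition. The fallback installs the chain before the allene and sets out from 1 and 9. Addition of 9 to diisopropyl squarate should give 4-hydroxy-2,3-diisopropoxy-4-nonadecylcyclobut-2-en-1-one F2. Hydride reduction of the remaining carbonyl (DIBAL-H, THF, −78 °C) should give 2,3-diisopropoxy-1-nonadecylcyclobut-2-ene-1,4-diol F3. Aqueous HCl should convert F3 by double 1,3-transposition into 3-nonadecylcyclobut-3-ene-1,2-dione F4. Addition of 5 to F4 at −78 °C is expected to prefer the carbonyl that is not deactivated by the β-alkyl group, the one next to the nonadecyl-bearing carbon, and aqueous work-up rejoins the route at 13. The weaker regiocontrol of this addition is the price of the shorter, acid-free endgame.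

Step 6. Hydroxide may add at the free C2–H position, or the hydroxyquinone anion may autoxidise and degrade in base. The fallback performs the demethylation at the arene oxidation level and sets out from 16. Reduction with aqueous Na2S2O4 (EtOAc/water) should give 3-methoxy-2-methyl-5-nonadecylbenzene-1,4-diol F5. BBr3 in CH2Cl2 (−78 to 0 °C) should cleave the aryl methyl ether to 3-methyl-6-nonadecylbenzene-1,2,4-triol F6. Exposure of F6 to air (or FeCl3) during work-up reoxidises it to the hydroxyquinone, and the route is rejoined at 17.

**Further compounds**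
F1 | step 5 | 5-methoxy-6-methylidene-3-nonadecyl-4-(trimethylsilyloxy)cyclohexa-2,4-dien-1-one | CCCCCCCCCCCCCCCCCCCC1=CC(=O)C(=C)C(OC)=C1O[Si](C)(C)C
F2 | step 3 | 4-hydroxy-2,3-diisopropoxy-4-nonadecylcyclobut-2-en-1-one | CCCCCCCCCCCCCCCCCCCC1(O)C(=O)C(OC(C)C)=C1OC(C)C
F3 | step 3 | 2,3-diisopropoxy-1-nonadecylcyclobut-2-ene-1,4-diol | CCCCCCCCCCCCCCCCCCCC1(O)C(O)C(OC(C)C)=C1OC(C)C
F4 | step 3 | 3-nonadecylcyclobut-3-ene-1,2-dione | CCCCCCCCCCCCCCCCCCCC1=CC(=O)C1=O
F5 | step 6 | 3-methoxy-2-methyl-5-nonadecylbenzene-1,4-diol | CCCCCCCCCCCCCCCCCCCc1cc(O)c(C)c(OC)c1O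
F6 | step 6 | 3-methyl-6-nonadecylbenzene-1,2,4-triol | CCCCCCCCCCCCCCCCCCCc1cc(O)c(C)c(O)c1O
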